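**Strategy.** The route rests on cutting ring A out of the flavanone. The resorcinol carbons C5–C8 with O5, O7 and the C8 prenyl group are the atoms of a γ-prenylated acetoacetate-derived 1,3-bis(silyloxy)diene, and C4a–C8a is the enol-ether double bond of a chiral 2-aryl-2,3-dihydropyran-4-one (rings B and C, with C2 already S). One cycloaddition–aromatisation forms C8–C8a and C4a–C5 and, by loss of HBr and methanol, the whole 5,7-dihydroxy-8-prenyl benzene ring with its regiochemistry. The precursor is the (S)-5-bromo-dihydropyranone with its catechol masked as silyl ethers, made by asymmetric hetero-Diels–Alder reaction and bromination. Buffered fluoride then frees the catechol.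

Key step: step 7

Assumption: the facial sense of the BINOL–titanium catalyst with this aldehyde is taken to parallel its usual sense with benzaldehyde-type substrates, (S)-BINOL leading to the (S)-dihydropyranone; the sense would be checked on the first batch and the antipodal ligand used if it were opposite.

Step 1
Reactants: 1 3,4-dihydroxybenzaldehyde
Product: 2 3,4-bis(tert-butyldimethylsilyloxy)benzaldehyde
Conditions: TBSCl, imidazole, DMF, rt
Reagents that add atoms: tert-butyldimethylsilyl chloride, CC(C)(C)[Si](C)(C)Cl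
Why: Imidazole-promoted silylation of phenols is routine, and silyl ethers are chosen over alkoxymethyl ethers because they leave at the end with buffered fluoride (no acid near the ortho-prenyl phenol), tolerate the acid of step 2, and make the arene less electron-rich, which disfavours ring bromination in step 3 and ionisation of the benzylic C2–O1 bond later.

Step 2
Reactants: 2 3,4-bis(tert-butyldimethylsilyloxy)benzaldehyde; 3 trans-1-methoxy-3-(trimethylsilyloxy)buta-1,3-diene
Product: 5 (S)-2-[3,4-bis(tert-butyldimethylsilyloxy)phenyl]-2,3-dihydro-4H-pyran-4-one, via silylated Mukaiyama aldol adduct 4 (not isolated)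
Conditions: (S)-BINOL (20 mol%), Ti(OiPr)4 (10 mol%), 4 Å MS, Et2O, −20 °C; then TFA (cat.), CH2Cl2, 0 °C
Reagents that add atoms: none
Why: Enantioselective hetero-Diels–Alder reaction in its Mukaiyama-aldol/cyclisation form: the BINOL–titanium(IV) Lewis acid binds the aldehyde and shields one enantioface, so the diene terminus adds to the other and sets C2 as S in the C–C bond-forming event, after which acid closes adduct 4 by oxa-Michael addition and loss of methanol without touching C2.

Step 3
Reactants: 5 (S)-2-[3,4-bis(tert-butyldimethylsilyloxy)phenyl]-2,3-dihydro-4H-pyran-4-one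
Product: 6 (S)-5-bromo-2-[3,4-bis(tert-butyldimethylsilyloxy)phenyl]-2,3-dihydro-4H-pyran-4-one
Conditions: NBS (1.05 equiv), CH2Cl2, 0 °C → rt
Reagents that add atoms: N-bromosuccinimide, O=C1CCC(=O)N1Br
Why: Electrophilic α-halogenation of a vinylogous ester: the enol-ether carbon C5 is the most nucleophilic site, bromonium transfer gives an O1-stabilised oxocarbenium ion that loses H-5 to restore the enone, and one equivalent at low temperature should spare the silyloxy-arene and the C2 centre.

Step 4
Reactants: 7 methyl acetoacetate; 8 prenyl bromide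
Product: 10 methyl 7-methyl-3-oxooct-6-enoate, via acetoacetate dianion 9 (not isolated)
Conditions: NaH, THF, 0 °C; n-BuLi, 0 °C; then 8, 0 °C → rt; aq. HCl
Reagents that add atoms: none
Why: Weiler dianion alkylation: the γ-carbanion of the acetoacetate dianion is far more nucleophilic than the stabilised α-position, so the allylic bromide is attacked by the terminal carbon only (SN2).

Step 5
Reactants: 10 methyl 7-methyl-3-oxooct-6-enoate
Product: 11 methyl 7-methyl-3-(trimethylsilyloxy)octa-2,6-dienoate
Conditions: TMSCl, Et3N, CH2Cl2, 0 °C → rt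
Reagents that add atoms: chlorotrimethylsilane, C[Si](C)(C)Cl
Why: O-Silylation of the β-keto ester enol under amine base (soft enolisation) gives the β-silyloxy enoate, the standard first stage of a 1,3-bis(silyloxy)diene synthesis; the double-bond geometry is immaterial.

Step 6
Reactants: 11 methyl 7-methyl-3-(trimethylsilyloxy)octa-2,6-dienoate
Product: 13 1-methoxy-7-methyl-1,3-bis(trimethylsilyloxy)octa-1,3,6-triene, via lithium dienolate 12 (not isolated)
Conditions: LDA, THF, −78 °C; then TMSCl, −78 °C → rt; used crude
Reagents that add atoms: chlorotrimethylsilane, C[Si](C)(C)Cl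
Why: Kinetic γ-deprotonation of the vinylogous ester by LDA and O-silylation of the dienolate gives the Chan-type 1-methoxy-1,3-bis(silyloxy)diene, which is moisture-sensitive and is therefore used crude after removal of salts and solvent.

Step 7
Reactants: 6 (S)-5-bromo-2-[3,4-bis(tert-butyldimethylsilyloxy)phenyl]-2,3-dihydro-4H-pyran-4-one; 13 1-methoxy-7-methyl-1,3-bis(trimethylsilyloxy)octa-1,3,6-triene
Product: 16 (2S)-2-[3,4-bis(tert-butyldimethylsilyloxy)phenyl]-5,7-dihydroxy-8-(3-methylbut-2-en-1-yl)chroman-4-one, via cis-fused bromo cycloadduct 14 (not isolated), via dehydrobrominated dienyl ketal 15 (not isolated)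
Conditions: 13 (2 equiv), PhMe, 80 °C; then iPr2NEt, 60 °C; then 1 M HCl, THF, 0 °C
Reagents that add atoms: none
Why: Proposed new method: the electron-rich diene 13 and the polarised α-bromo vinylogous ester 6 are expected to combine in an asynchronous normal-demand [4+2] cycloaddition, the prenyl-bearing diene terminus (future C8) bonding first to the oxygen-bearing β-carbon C8a and the ketene-acetal carbon (future C5) then closing onto the bromine-bearing C4a to give 14; the hindered amine removes HBr across C8a–C4a to give 15, and dilute acid cleaves the mixed silyl ketal and the silyl enol ether so that loss of methanol and a proton shift from C8 deliver the resorcinol. The closest known reaction type is the regiocontrolled cycloaddition–aromatisation of 1,3-bis(silyloxy)dienes and related ketene-acetal dienes with halo-quinones and other α-halo enones; a β-alkoxy bromo-enone has not been used as the 2π partner. Ring A closes as the six-membered ring of an intermolecular [4+2] annulation (in the stepwise limit a Michael addition followed by a 6-(enolexo)-exo-trig attack of C4a on the carboxonium carbon). No new stereocentre survives, because the four transient ring centres are erased on aromatisation, and C2 is untouched because no Lewis acid able to ionise the benzylic C2–O1 bond is present. The regiochemistry follows from the polarity of the partners (the γ-carbon is the most nucleophilic diene terminus and C8a the most electrophilic carbon of the bromo-enone), and O1 is retained because C4a carries no hydrogen in the adduct, so the β-alkoxy ketone cannot enolise toward C8a. The demanding point is that H-8a and Br-4a are cis in the adduct, so the dehydrobromination must be a syn process pulled by formation of the push–pull enone and finally the arene, and a weak hindered base is used so that C8 is not deprotonated, which would expel O1 instead.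

Step 8
Reactants: 16 (2S)-2-[3,4-bis(tert-butyldimethylsilyloxy)phenyl]-5,7-dihydroxy-8-(3-methylbut-2-en-1-yl)chroman-4-one
Product: 17 (2S)-2-(3,4-dihydroxyphenyl)-5,7-dihydroxy-8-(3-methylbut-2-en-1-yl)chroman-4-one
Conditions: TBAF, AcOH (1:1), THF, 0 °C
Reagents that add atoms: none
Why: Fluoride cleavage of aryl silyl ethers; acetic acid buffering keeps the medium near neutral, so the flavanone should not open to the chalcone (no racemisation at C2) and the prenyl group and free resorcinol are left alone.

**Compound list**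

1 | 3,4-dihydroxybenzaldehyde | O=Cc1ccc(O)c(O)c1 | starting material
2 | 3,4-bis(tert-butyldimethylsilyloxy)benzaldehyde | O=Cc1ccc(O[Si](C)(C)C(C)(C)C)c(O[Si](C)(C)C(C)(C)C)c1 | intermediate
3 | trans-1-methoxy-3-(trimethylsilyloxy)buta-1,3-diene | CO/C=C/C(=C)O[Si](C)(C)C | starting material
4 | (1E,5S)-5-[3,4-bis(tert-butyldimethylsilyloxy)phenyl]-1-methoxy-5-(trimethylsilyloxy)pent-1-en-3-one (formed in the flask) | CO/C=C/C(=O)C[C@H](O[Si](C)(C)C)c1ccc(O[Si](C)(C)C(C)(C)C)c(O[Si](C)(C)C(C)(C)C)c1 | intermediate
5 | (S)-2-[3,4-bis(tert-butyldimethylsilyloxy)phenyl]-2,3-dihydro-4H-pyran-4-one | O=C1C=CO[C@H](c2ccc(O[Si](C)(C)C(C)(C)C)c(O[Si](C)(C)C(C)(C)C)c2)C1 | intermediate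
6 | (S)-5-bromo-2-[3,4-bis(tert-butyldimethylsilyloxy)phenyl]-2,3-dihydro-4H-pyran-4-one | O=C1C(Br)=CO[C@H](c2ccc(O[Si](C)(C)C(C)(C)C)c(O[Si](C)(C)C(C)(C)C)c2)C1 | intermediate
7 | methyl acetoacetate | COC(=O)CC(C)=O | starting material
8 | prenyl bromide (1-bromo-3-methylbut-2-ene) | CC(C)=CCBr | starting material
9 | sodium lithium dianion of methyl acetoacetate (formed in the flask) | [Na+].[Li+].[CH2-]C(=O)[CH-]C(=O)OC | intermediate
10 | methyl 7-methyl-3-oxooct-6-enoate | COC(=O)CC(=O)CCC=C(C)C | intermediate
11 | methyl 7-methyl-3-(trimethylsilyloxy)octa-2,6-dienoate (2E/2Z mixture, geometry immaterial) | COC(=O)C=C(CCC=C(C)C)O[Si](C)(C)C | intermediate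
12 | lithium dienolate of 11 (formed in the flask) | [Li+].COC([O-])=CC(O[Si](C)(C)C)=CCC=C(C)C | intermediate
13 | 1-methoxy-7-methyl-1,3-bis(trimethylsilyloxy)octa-1,3,6-triene (3Z drawn; C1 geometry unassigned) | COC(O[Si](C)(C)C)=C/C(O[Si](C)(C)C)=C/CC=C(C)C | intermediate
14 | (2S)-4a-bromo-2-[3,4-bis(tert-butyldimethylsilyloxy)phenyl]-5-methoxy-8-(3-methylbut-2-en-1-yl)-5,7-bis(trimethylsilyloxy)-2,3,4a,5,8,8a-hexahydro-4H-chromen-4-one (cis ring fusion; transient centres unassigned; formed in the flask) | O=C1C[C@@H](c3ccc(O[Si](C)(C)C(C)(C)C)c(O[Si](C)(C)C(C)(C)C)c3)OC2C(CC=C(C)C)C(O[Si](C)(C)C)=CC(OC)(O[Si](C)(C)C)C12Br | intermediate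
15 | (2S)-2-[3,4-bis(tert-butyldimethylsilyloxy)phenyl]-5-methoxy-8-(3-methylbut-2-en-1-yl)-5,7-bis(trimethylsilyloxy)-2,3,5,8-tetrahydro-4H-chromen-4-one (C5 and C8 unassigned; formed in the flask) | O=C1C[C@@H](c3ccc(O[Si](C)(C)C(C)(C)C)c(O[Si](C)(C)C(C)(C)C)c3)OC2=C1C(OC)(O[Si](C)(C)C)C=C(O[Si](C)(C)C)C2CC=C(C)C | intermediate
16 | (2S)-2-[3,4-bis(tert-butyldimethylsilyloxy)phenyl]-5,7-dihydroxy-8-(3-methylbut-2-en-1-yl)chroman-4-one | CC(C)=CCc1c(O)cc(O)c2c1O[C@H](c1ccc(O[Si](C)(C)C(C)(C)C)c(O[Si](C)(C)C(C)(C)C)c1)CC2=O | intermediate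
17 | (2S)-2-(3,4-dihydroxyphenyl)-5,7-dihydroxy-8-(3-methylbut-2-en-1-yl)chroman-4-one | CC(C)=CCc1c(O)cc(O)c2c1O[C@H](c1ccc(O)c(O)c1)CC2=O | target

**Step count.** Total: 8 steps. Longest linear sequence: 5 steps (1 → 2 → 5 → 6 → 16 → 17; the diene branch 7 → 10 → 11 → 13 → 16 → 17 is equally long).

**Steps most likely to fail**

1. Step 7 (cycloaddition–aromatisation, proposed new method). Three processes may go wrong:
 - the β-alkoxy bromo-enone may be too weak a 2π partner, so the diene decomposes before it adds;
 - the cis H-8a/Br-4a pair may resist syn-elimination;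
 - base may deprotonate C8 and open ring C at C8a–O1, after which the ring aromatises without its oxygen.

 The fallback uses known chemistry and a different approach: the prenyl group is put onto a ready-made ring A. It sets out from prenyl bromide 8 and comes back to the route at target 17. Commercial (S)-eriodictyol F1 would be silylated at its three non-chelated hydroxyls (TBSCl, imidazole, DMF, 0 °C) to give (2S)-7,3',4'-tris-O-(tert-butyldimethylsilyl)eriodictyol F2. The chelated 5-hydroxyl would then be O-alkylated with 8 under neutral silver(I) oxide conditions (a Mitsunobu etherification with prenol is the equivalent base-free option) to give the 5-O-prenyl ether F3. Europium(III)-catalysed aromatic Claisen rearrangement to C6 followed by Cope shift to C8 (Eu(fod)3, CHCl3, 60 °C) should give F4, the (2S)-7,3',4'-tris-O-(tert-butyldimethylsilyl) derivative of the target. Under the conditions of step 8, F4 should lose its three silyl groups to give 17.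

2. Step 2 (asymmetric hetero-Diels–Alder). The electron-rich, ortho-silyloxy aldehyde may bind the catalyst poorly, giving slow turnover or poor facial selectivity, and the absolute sense rests on analogy. The fallback takes the stereocentre from an asymmetric hydrogenation and the ring from an ynone cyclisation. It sets out from aldehyde 2 and comes back at dihydropyranone 5. Roskamp homologation of 2 (ethyl diazoacetate, cat. SnCl2, CH2Cl2) would give ethyl 3-[3,4-bis(tert-butyldimethylsilyloxy)phenyl]-3-oxopropanoate F5. Noyori hydrogenation with a Ru(II) catalyst carrying an (R)-BINAP-type ligand would follow; the usual sense for β-keto esters corresponds to the (S)-aryl carbinol, giving ethyl (S)-3-[3,4-bis(tert-butyldimethylsilyloxy)phenyl]-3-hydroxypropanoate F6. Conversion with MeNH(OMe)·HCl/i-PrMgCl would give the Weinreb amide F7, and ethynylmagnesium bromide would give (S)-5-[3,4-bis(tert-butyldimethylsilyloxy)phenyl]-5-hydroxypent-1-yn-3-one F8. 6-endo-dig oxa-Michael cyclisation of F8 (Et2NH, then mild acid, or cat. AgOTf) should give 5.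

3. Step 3 (α-bromination). Bromine may attack the silyloxy-arene or add twice, and adventitious HBr may strip silyl ethers, instead of clean monobromination at C5. The fallback changes the C4a leaving group to one that is introduced by a softer electrophile and that eliminates thermally in the syn sense. It sets out from 5 and comes back at intermediate 15, hence 16. Sulfenylation of 5 (PhSCl, CH2Cl2, −78 °C; then Et3N) would give (S)-2-[3,4-bis(tert-butyldimethylsilyloxy)phenyl]-5-(phenylthio)-2,3-dihydro-4H-pyran-4-one F9. Oxidation with one equivalent of mCPBA at −78 °C would give the sulfoxide F10 as a mixture of sulfur epimers. Cycloaddition of F10 with diene 13 in toluene should give the sulfinyl cycloadduct F11, in which the sulfinyl group and H-8a are cis. F11 is expected to lose benzenesulfenic acid by thermal syn-elimination to give 15, which the acid work-up of step 7 converts into 16.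

**Further compounds**

F1 | step 7 | (S)-eriodictyol | O=C1C[C@@H](c2ccc(O)c(O)c2)Oc2cc(O)cc(O)c12
F2 | step 7 | (2S)-7,3',4'-tris-O-(tert-butyldimethylsilyl)eriodictyol | O=C1C[C@@H](c2ccc(O[Si](C)(C)C(C)(C)C)c(O[Si](C)(C)C(C)(C)C)c2)Oc2cc(O[Si](C)(C)C(C)(C)C)cc(O)c12
F3 | step 7 | (2S)-5-O-prenyl-7,3',4'-tris-O-(tert-butyldimethylsilyl)eriodictyol | O=C1C[C@@H](c2ccc(O[Si](C)(C)C(C)(C)C)c(O[Si](C)(C)C(C)(C)C)c2)Oc2cc(O[Si](C)(C)C(C)(C)C)cc(OCC=C(C)C)c12
F4 | step 7 | (2S)-7,3',4'-tris-O-(tert-butyldimethylsilyl) derivative of the target | CC(C)=CCc1c(O[Si](C)(C)C(C)(C)C)cc(O)c2c1O[C@H](c1ccc(O[Si](C)(C)C(C)(C)C)c(O[Si](C)(C)C(C)(C)C)c1)CC2=O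
F5 | step 2 | ethyl 3-[3,4-bis(tert-butyldimethylsilyloxy)phenyl]-3-oxopropanoate | CCOC(=O)CC(=O)c1ccc(O[Si](C)(C)C(C)(C)C)c(O[Si](C)(C)C(C)(C)C)c1
F6 | step 2 | ethyl (S)-3-[3,4-bis(tert-butyldimethylsilyloxy)phenyl]-3-hydroxypropanoate | CCOC(=O)C[C@H](O)c1ccc(O[Si](C)(C)C(C)(C)C)c(O[Si](C)(C)C(C)(C)C)c1
F7 | step 2 | (S)-3-[3,4-bis(tert-butyldimethylsilyloxy)phenyl]-3-hydroxy-N-methoxy-N-methylpropanamide | CON(C)C(=O)C[C@H](O)c1ccc(O[Si](C)(C)C(C)(C)C)c(O[Si](C)(C)C(C)(C)C)c1
F8 | step 2 | (S)-5-[3,4-bis(tert-butyldimethylsilyloxy)phenyl]-5-hydroxypent-1-yn-3-one | C#CC(=O)C[C@H](O)c1ccc(O[Si](C)(C)C(C)(C)C)c(O[Si](C)(C)C(C)(C)C)c1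
F9 | step 3 | (S)-2-[3,4-bis(tert-butyldimethylsilyloxy)phenyl]-5-(phenylthio)-2,3-dihydro-4H-pyran-4-one | O=C1C(Sc3ccccc3)=CO[C@H](c2ccc(O[Si](C)(C)C(C)(C)C)c(O[Si](C)(C)C(C)(C)C)c2)C1
F10 | step 3 | (2S)-2-[3,4-bis(tert-butyldimethylsilyloxy)phenyl]-5-(phenylsulfinyl)-2,3-dihydro-4H-pyran-4-one (sulfur epimers) | O=C1C(S(=O)c3ccccc3)=CO[C@H](c2ccc(O[Si](C)(C)C(C)(C)C)c(O[Si](C)(C)C(C)(C)C)c2)C1
F11 | step 3 | (2S)-2-[3,4-bis(tert-butyldimethylsilyloxy)phenyl]-5-methoxy-8-(3-methylbut-2-en-1-yl)-4a-(phenylsulfinyl)-5,7-bis(trimethylsilyloxy)-2,3,4a,5,8,8a-hexahydro-4H-chromen-4-one (transient centres unassigned) | O=C1C[C@@H](c3ccc(O[Si](C)(C)C(C)(C)C)c(O[Si](C)(C)C(C)(C)C)c3)OC2C(CC=C(C)C)C(O[Si](C)(C)C)=CC(OC)(O[Si](C)(C)C)C12S(=O)c1ccccc1
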